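Follow the impurity. A trace of catalyst couples starting material with coupling partner to target, while some starting material goes elsewhere.

| setting | noon | autumn | violet | teal | red | amber | blue |
|---|---|---|---|---|---|---|---|
| starting material | 2 mM | 2 mM | 2.0 mM | 2.0 mM | 2.0 mM | 2.0 mM | 2.0 mM (fed, over 10 min) |
| coupling partner | 1.05 equiv | 1.05 equiv | 1.05 equiv (in portions, 2, over 10 min) | 1.05 equiv (fed, over 2.5 min) | 1.05 equiv (fed, over 10 min) | 1.05 equiv | 1.05 equiv |
| protic impurity | 0.60 mM | 0.90 mM | 0.600 mM | 0.600 mM | 0.600 mM | 0.600 mM | 0.600 mM |
| free catalyst | 0.1 mol% | 0.1 mol% | 0.1 mol% | 0.1 mol% | 0.1 mol% | 0.1 mol% | 0.1 mol% |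
| added ligand | 1.5 µM | 1.5 µM | 1.5 µM | 1.5 µM | 1.5 µM | 1.5 µM | 1.5 µM |
| remark | run made earlier | run made earlier | first portion at the start, last at 10 min | all else is in the flask from the start; the feed brings no volume worth counting | all else is in the flask from the start; the feed brings no volume worth counting | everything together at the start | all else is in the flask from the start; the feed brings no volume worth counting |
| time |  |  | 12 min | 12 min | 12 min | 12 min | 12 min |

| run | time / min | side product / % | target / % |
|---|---|---|---|
| noon | 1.00 | 2.4 | 58.9 |
| noon | 1.50 | 2.9 | 72.1 |
| noon | 2.50 | 2.6 | 78.9 |
| noon | 4.00 | 2.8 | 79.7 |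
| noon | 8.00 | 3.2 | 79.9 |
| noon | 12.0 | 3.5 | 79.6 |
| autumn | 0.667 | 1.2 | 43.4 |
| autumn | 1.33 | 2.4 | 64.9 |
| autumn | 2.00 | 2.5 | 72.7 |
| autumn | 2.50 | 2.5 | 73.5 |
| autumn | 3.00 | 2.5 | 73.6 |
| autumn | 4.00 | 2.3 | 73.9 |

(readings scatter by 0.3 percentage points)

1. the flask that comes out highest in amount of side product, in percent of the starting material charged, or "all alike" when all lie within 1.5 percentage points (violet / teal / red / amber / blue / all alike)
2. side product at the end, in percent of the starting material charged, violet
3. side product at the end, in percent of the starting material charged, teal
4. side product at the end, in percent of the starting material charged, red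
5. side product at the end, in percent of the starting material charged, amber
6. side product at the end, in percent of the starting material charged, blue

- percentages count the starting material that a species holds: one side product counts as two

The noon run holds protic impurity worth 30.0% of the starting material, yet target and side product leave 16.9% missing. The autumn run holds impurity worth 45.0%, and 23.8% is missing. The reckoning here takes the missing part as starting material lost one to one to impurity, so part of the impurity stays. Its loss is taken as first order in impurity, at a rate following [starting material], and a logarithm measures that: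

impurity decades = lg([protic impurity] at start / [protic impurity] at end)

noon: 0.360; autumn: 0.327

So the impurity decades read alike in the two runs, although the charges differ. In this reckoning the number measures exposure to [starting material], and the noon side product is read against it:

noon side product per decade: 9.73%

The readings also give a mean [starting material] of about 0.550 mM over the first 2.50 min of noon. In violet, the first portion brings half of the coupling partner, and the reckoning takes a mean [starting material] of 0.500 mM across the 10 min between portions:

violet decades: 1.31; violet side product: 12.7%

The forecast differs from this reckoning. It names violet highest at 15% (8% to 21%), with red 13%, teal 6.5%, amber 3.5% and blue 1.2%, on the ground that “Starving the flask of partner keeps a high for longer, so side product grows”.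

    catalyst intermediate C → by-product + catalyst intermediate D (k = 299 s⁻¹)
    catalyst intermediate A ⇌ catalyst intermediate B (K = 76.9, k = 365 s⁻¹)
    catalyst intermediate D → free catalyst + target (k = 43.2 s⁻¹)
    starting material + target → side product (k = 0.543 M⁻¹ s⁻¹)
    free catalyst + added ligand ⇌ idle complex, settled at all times (K = 2.68 × 10⁵ M⁻¹)
    starting material + protic impurity → quenched substrate (k = 10.3 M⁻¹ s⁻¹)
    starting material + free catalyst ⇌ catalyst intermediate A (K = 407 M⁻¹, k = 37300 M⁻¹ s⁻¹)
    coupling partner + catalyst intermediate B ⇌ catalyst intermediate C (K = 113 M⁻¹, k = 1.37 × 10⁵ M⁻¹ s⁻¹)

Violet gives 12.8%, the highest, then red 7.01%, teal 3.46%, amber 3.00% and blue 2.13%. Red lies 6 percentage points below the forecast and ends with 63.9% target. At 12.0 min, violet keeps 5.3% of its impurity, which is 1.28 decades against noon's 0.360, at 10.00% side product per decade. Red keeps 2.9% of its impurity, which is 1.53 decades, at 4.58% side product per decade.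

The numbers in the tables come from a simulation on assumed constants.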